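Read the X column of the two earlier runs first: X reacts with E, and E is the concentration I could not see.

all flasks: Z 1.8 mM (held)

|  | X | remark | time |
|---|---|---|---|
| south-west | 3.6 mM | run made earlier |  |
| north-west | 51 mM | run made earlier |  |
| spring | 20 mM |  | 25 min |
| dawn | 60 mM |  | 25 min |
| winter | 5.0 mM |  | 25 min |
| summer | 80 mM |  | 25 min |
| midnight | 40 mM |  | 25 min |

| run | time / min | G / % | X / % |
|---|---|---|---|
| south-west | 0.833 | 0 | 97.0 |
| south-west | 2.50 | 1.1 | 90.1 |
| south-west | 4.00 | 0 | 83.7 |
| south-west | 6.00 | 2.5 | 74.9 |
| south-west | 10.0 | 7.7 | 58.4 |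
| south-west | 12.0 | 10.2 | 53.5 |
| north-west | 1.00 | 0 | 95.8 |
| north-west | 1.50 | 0 | 95.8 |
| north-west | 3.00 | 0 | 90.3 |
| north-west | 5.00 | 0 | 83.4 |
| north-west | 8.00 | 2.6 | 75.5 |
| north-west | 12.0 | 4.9 | 65.5 |

(standard deviation of a reading: 1 percentage point)

- amounts and yields of G count D too
- at the start none of E is dissolved
- what may be going on: X + E -> J + L; E + J -> Q + L; E + Q -> G + L; E + G <-> D; Z <-> E

1. ranking by amount of G, in percent of the X charged, from high to low, at 25 min (spring / dawn / winter / summer / midnight)
2. the amount of G, in percent of the X charged of the flask you put first, at 25 min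
3. the amount of G, in percent of the X charged of the flask you put last, at 25 min

I set the columns against each other. South-west at 6.00 min read X 74.9 % and G 2.5 %. North-west at 8.00 min read X 75.5 % and G 2.6 %. In this pair, like X lost went with like G at different clock times, within the scatter of 1 percentage point. So I ranked G by X lost.

The last rows gave the rate. At fixed E, X falls pseudo-first-order, so I defined λ as the natural log of charged X over X left, divided by time. At 12.0 min south-west gave 0.0521 min⁻¹ and north-west 0.0353 min⁻¹, slower by a factor 1.48. Z was held alike in both, so I read that factor as a lower E in the heavier flask.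

I let E enter in proportion to its gap below saturation, 1.8 mM, and leave in proportion to charge c times E. Then E is saturation divided by one plus c/h, and λ follows E. Solving the two runs gave 95.5 mM for h, the charge of X at which E stands at half of saturation. This is a reading and carries the scatter. The same runs gave 0.0541 min⁻¹ for λ at vanishing charge.

At 25 min my rule left X at 27.7 % in winter, 32.7 % in spring, 38.6 % in midnight, 43.6 % in dawn and 47.9 % in summer. I committed to G falling in that order, without a G value of my own.

The forecast gave winter > spring > midnight > dawn > summer, with 38 % first and 14 % last: “G percent therefore falls steadily with loading”.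

The flasks ranked winter > spring > midnight > dawn > summer, from 40.1 % to 14.1 %, D counted in G.

    X + E → J + L (k = 0.510 M⁻¹ s⁻¹)
    E + J → Q + L (k = 2.10 M⁻¹ s⁻¹)
    E + Q → G + L (k = 0.940 M⁻¹ s⁻¹)
    E + G ⇌ D, settled at all times (K = 430 M⁻¹)
    Z ⇌ E, rate k5*(csat - [E]) (kL = 0.0630 s⁻¹)

At 25.0 min summer held X 49.9 % against my 47.9 %. Its E stood at 0.884 mM, half of saturation, and h gave 0.980 mM. Summer read at 1.0 h held X 17.3 %, where the same λ gave 17.1 %.

The numbers in the tables are calculated with constants of no real substance, noise included.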